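**Retrosynthetic overview**
- The strategy rests on C2 of ring C, the only stereocentre: a benzylic ether carbon that carries ring B and lies beta to the C4 ketone. Cutting the C2–C1' bond gives a flat 7-siloxy-6,8-diprenylchromone (fragment 1) and a 4-siloxy-3-prenylphenylboronic acid (fragment 2), joined by a ligand-controlled palladium-catalysed 1,4-addition that sets 2S.
- The prenyl groups at C6, C8 and C3' each stand ortho to a phenol oxygen (O7 or O4'), so each is delivered from that oxygen: O-alkylation with a tertiary propargyl chloride, semihydrogenation, aromatic Claisen rearrangement.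
- Ring order: ring A is bought as 2,4-dihydroxyacetophenone and prenylated twice; ring C is closed through O1–C2 as an achiral pyranone via an enaminone; ring B (from 4-bromophenol) is prenylated and borylated separately; the fragments are united last and both silyl ethers removed.

Key step: step 15

Assumption: the sense of induction is taken from the usual model for this catalyst with cyclic enones, under which the (R)-ligand should place the aryl group on the face of C2 that gives 2S; if the opposite sense is found, the (S)-ligand is used. Prenyl means 3-methylbut-2-enyl throughout.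

Step 1
Reactants: 1 2,4-dihydroxyacetophenone; 2 3-chloro-3-methylbut-1-yne
Product: 3 1-[2-hydroxy-4-(2-methylbut-3-yn-2-yloxy)phenyl]ethanone
Conditions: 2 (1.5 equiv), DBU (1.5 equiv), CuCl2·2H2O (1 mol%), MeCN, 0 °C to rt
Reagents that add atoms: none
Why: Copper-catalysed propargylic O-alkylation of a phenol with a tertiary propargyl chloride, selective for the 4-hydroxyl because the 2-hydroxyl is tied up in a hydrogen bond to the acetyl carbonyl and is both less acidic and more hindered.

Step 2
Reactants: 3 1-[2-hydroxy-4-(2-methylbut-3-yn-2-yloxy)phenyl]ethanone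
Product: 4 1-[2-hydroxy-4-(2-methylbut-3-en-2-yloxy)phenyl]ethanone
Conditions: H2 (1 atm), Pd/CaCO3 poisoned with Pb(OAc)2 (Lindlar catalyst), quinoline, EtOAc, rt
Reagents that add atoms: none
Why: Lindlar semihydrogenation of the terminal alkyne should stop at the alkene and leave the aryl ketone untouched.

Step 3
Reactants: 4 1-[2-hydroxy-4-(2-methylbut-3-en-2-yloxy)phenyl]ethanone
Product: 5 2,4-dihydroxy-3-prenylacetophenone
Conditions: PhNEt2, 190 °C, Ar
Reagents that add atoms: none
Why: Aromatic Claisen rearrangement ([3,3] shift with allylic transposition) turns the 1,1-dimethylallyl ether into a C-prenyl group, directed to C3 between the two oxygens by the bond fixation of the chelated 2-hydroxyketone; any 5-prenyl regioisomer need not be removed, since steps 4 to 6 take it to the same diprenyl ketone.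

Step 4
Reactants: 5 2,4-dihydroxy-3-prenylacetophenone; 2 3-chloro-3-methylbut-1-yne
Product: 6 1-[2-hydroxy-4-(2-methylbut-3-yn-2-yloxy)-3-prenylphenyl]ethanone
Conditions: 2 (2 equiv), DBU (2 equiv), CuCl2·2H2O (2 mol%), MeCN, 0 °C to rt
Reagents that add atoms: none
Why: The same copper-catalysed propargylic O-alkylation, again confined to the non-chelated 4-hydroxyl, which remains accessible although it now has one ortho substituent.

Step 5
Reactants: 6 1-[2-hydroxy-4-(2-methylbut-3-yn-2-yloxy)-3-prenylphenyl]ethanone
Product: 7 1-[2-hydroxy-4-(2-methylbut-3-en-2-yloxy)-3-prenylphenyl]ethanone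
Conditions: H2 (1 atm), Pd/CaCO3 poisoned with Pb(OAc)2 (Lindlar catalyst), quinoline, EtOAc, rt
Reagents that add atoms: none
Why: Lindlar semihydrogenation reduces only the terminal alkyne; the trisubstituted prenyl alkene is far too slow to compete on the poisoned catalyst.

Step 6
Reactants: 7 1-[2-hydroxy-4-(2-methylbut-3-en-2-yloxy)-3-prenylphenyl]ethanone
Product: 8 2,4-dihydroxy-3,5-diprenylacetophenone
Conditions: PhNEt2, 190 °C, Ar
Reagents that add atoms: none
Why: Aromatic Claisen rearrangement can only end at C5, the single free ortho carbon, because a shift onto the substituted C3 gives a dienone that cannot tautomerise and reverts, and the basic solvent suppresses acid-catalysed chroman formation.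

Step 7
Reactants: 8 2,4-dihydroxy-3,5-diprenylacetophenone
Product: 9 1-[4-(tert-butyldimethylsilyloxy)-2-hydroxy-3,5-diprenylphenyl]ethanone
Conditions: TBSCl (1.2 equiv), imidazole (2.5 equiv), DMF, rt
Reagents that add atoms: tert-butyldimethylsilyl chloride, CC(C)(C)[Si](C)(C)Cl
Why: Imidazole-promoted O-silylation takes the free 4-hydroxyl, while the 2-hydroxyl, hydrogen-bonded to the ketone, should stay unsilylated.

Step 8
Reactants: 9 1-[4-(tert-butyldimethylsilyloxy)-2-hydroxy-3,5-diprenylphenyl]ethanone; 10 N,N-dimethylformamide dimethyl acetal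
Product: 11 (E)-1-[4-(tert-butyldimethylsilyloxy)-2-hydroxy-3,5-diprenylphenyl]-3-(dimethylamino)prop-2-en-1-one
Conditions: 10 (3 equiv), toluene, 90 °C
Reagents that add atoms: none
Why: Condensation of the methyl ketone with the amide acetal (enaminone formation) should give the E vinylogous amide; the 4-oxygen is masked so that the acetal cannot methylate it.

Step 9
Reactants: 11 (E)-1-[4-(tert-butyldimethylsilyloxy)-2-hydroxy-3,5-diprenylphenyl]-3-(dimethylamino)prop-2-en-1-one
Product: 12 7-(tert-butyldimethylsilyloxy)-6,8-diprenyl-4H-chromen-4-one (fragment 1)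
Conditions: AcOH (5 equiv), toluene, 70 °C
Reagents that add atoms: none
Why: Acid-promoted intramolecular oxa-Michael addition of the 2-hydroxyl to the protonated enaminone followed by elimination of dimethylamine (the enaminone chromone synthesis) closes ring C through O1–C2, and anhydrous acetic acid should spare both the hindered aryl silyl ether and the prenyl alkenes.

Step 10
Reactants: 13 4-bromophenol; 2 3-chloro-3-methylbut-1-yne
Product: 14 1-bromo-4-(2-methylbut-3-yn-2-yloxy)benzene
Conditions: 2 (1.5 equiv), DBU (1.5 equiv), CuCl2·2H2O (1 mol%), MeCN, 0 °C to rt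
Reagents that add atoms: none
Why: Copper-catalysed propargylic O-alkylation of an unhindered phenol with the tertiary propargyl chloride.

Step 11
Reactants: 14 1-bromo-4-(2-methylbut-3-yn-2-yloxy)benzene
Product: 15 1-bromo-4-(2-methylbut-3-en-2-yloxy)benzene
Conditions: H2 (1 atm), Pd/CaCO3 poisoned with Pb(OAc)2 (Lindlar catalyst), quinoline, EtOAc, rt
Reagents that add atoms: none
Why: Lindlar semihydrogenation of the alkyne; the poisoned catalyst should not hydrogenolyse the aryl bromide.

Step 12
Reactants: 15 1-bromo-4-(2-methylbut-3-en-2-yloxy)benzene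
Product: 16 4-bromo-2-prenylphenol
Conditions: PhNEt2, 160 °C, Ar
Reagents that add atoms: none
Why: Aromatic Claisen rearrangement to either of the two equivalent ortho carbons, the para position being blocked by bromine.

Step 13
Reactants: 16 4-bromo-2-prenylphenol
Product: 17 (4-bromo-2-prenylphenoxy)(tert-butyl)dimethylsilane
Conditions: TBSCl (1.2 equiv), imidazole (2.5 equiv), DMF, rt
Reagents that add atoms: tert-butyldimethylsilyl chloride, CC(C)(C)[Si](C)(C)Cl
Why: Standard imidazole-promoted silylation masks the phenol before metalation.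

Step 14
Reactants: 17 (4-bromo-2-prenylphenoxy)(tert-butyl)dimethylsilane
Product: 20 4-(tert-butyldimethylsilyloxy)-3-prenylphenylboronic acid (fragment 2), via the aryllithium 18 (not isolated), via the lithium triisopropyl arylborate 19 (not isolated)
Conditions: n-BuLi (1.05 equiv), THF, −78 °C; B(OiPr)3 (1.5 equiv), −78 °C to rt; 1 M HCl, 0 °C
Reagents that add atoms: triisopropyl borate, CC(C)OB(OC(C)C)OC(C)C; water, O; n-butyllithium, [Li]CCCC (lithium of 18 and 19 only)
Why: Bromine–lithium exchange at −78 °C outruns deprotonation of the benzylic allylic CH2, the lithium sits para to the silyl ether so no silyl migration is possible, and borate trapping with brief mild hydrolysis is the standard route to an arylboronic acid.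

Step 15
Reactants: 12 7-(tert-butyldimethylsilyloxy)-6,8-diprenyl-4H-chromen-4-one; 20 4-(tert-butyldimethylsilyloxy)-3-prenylphenylboronic acid
Product: 21 (2S)-7-(tert-butyldimethylsilyloxy)-2-[4-(tert-butyldimethylsilyloxy)-3-prenylphenyl]-6,8-diprenylchroman-4-one
Conditions: 20 (2 equiv), Pd(OCOCF3)2 (5 mol%), (R)-4-tert-butyl-2-(pyridin-2-yl)-4,5-dihydrooxazole (6 mol%), NH4PF6 (30 mol%), H2O (5 equiv), ClCH2CH2Cl, 60 °C
Reagents that add atoms: none
Why: The boronic acid 20 transmetalates to the cationic divalent palladium centre held by the pyridine–oxazoline ligand, the C2=C3 bond of chromone 12 inserts into the Pd–aryl bond with the aryl group delivered to C2, and water protonates the resulting palladium enolate at C3, so the catalyst returns without any change of oxidation state. The closest known reaction type is this same palladium-catalysed asymmetric conjugate addition of arylboronic acids to chromones and cyclic enones, here carried onto prenylated partners. No ring is closed: ring C already exists as the pyranone and simply becomes the chroman-4-one as the C2–C1' and C3–H bonds form. The new stereocentre C2 is controlled solely by the ligand, whose tert-butyl group blocks one enantioface of the flat, achiral enone in the insertion step, the (R)-ligand being chosen for 2S. The step needs enantiofacial selectivity, supplied by the ligand, and chemoselectivity for the polarised enone over the three prenyl alkenes, which their trisubstitution and weak binding to cationic palladium should secure, while the silyl ethers on O7 and O4' shut off palladium-mediated oxidative cyclisation of ortho-prenylphenols to chromenes. The 7-siloxy group, crowded between two prenyl groups, should donate little into the enone, and the near-neutral medium should prevent retro-oxa-Michael opening of ring C, so the configuration once set should hold.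

Step 16
Reactants: 21 (2S)-7-(tert-butyldimethylsilyloxy)-2-[4-(tert-butyldimethylsilyloxy)-3-prenylphenyl]-6,8-diprenylchroman-4-one
Product: 22 (2S)-7-hydroxy-2-(4-hydroxy-3-prenylphenyl)-6,8-diprenylchroman-4-one (target)
Conditions: Bu4NF (2.5 equiv), AcOH (2.5 equiv), THF, 0 °C
Reagents that add atoms: none
Why: Fluoride-mediated cleavage of both aryl silyl ethers, buffered with acetic acid so that no free phenoxide persists to open ring C by E1cB to the chalcone, should release the target with C2 intact.

**Compound list**
1 | 2,4-dihydroxyacetophenone | CC(=O)c1ccc(O)cc1O | starting material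
2 | 3-chloro-3-methylbut-1-yne | CC(C)(Cl)C#C | starting material
3 | 1-[2-hydroxy-4-(2-methylbut-3-yn-2-yloxy)phenyl]ethanone | CC(=O)c1ccc(OC(C)(C)C#C)cc1O | intermediate
4 | 1-[2-hydroxy-4-(2-methylbut-3-en-2-yloxy)phenyl]ethanone | CC(=O)c1ccc(OC(C)(C)C=C)cc1O | intermediate
5 | 2,4-dihydroxy-3-prenylacetophenone | CC(=O)c1ccc(O)c(CC=C(C)C)c1O | intermediate
6 | 1-[2-hydroxy-4-(2-methylbut-3-yn-2-yloxy)-3-prenylphenyl]ethanone | CC(=O)c1ccc(OC(C)(C)C#C)c(CC=C(C)C)c1O | intermediate
7 | 1-[2-hydroxy-4-(2-methylbut-3-en-2-yloxy)-3-prenylphenyl]ethanone | CC(=O)c1ccc(OC(C)(C)C=C)c(CC=C(C)C)c1O | intermediate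
8 | 2,4-dihydroxy-3,5-diprenylacetophenone | CC(=O)c1cc(CC=C(C)C)c(O)c(CC=C(C)C)c1O | intermediate
9 | 1-[4-(tert-butyldimethylsilyloxy)-2-hydroxy-3,5-diprenylphenyl]ethanone | CC(=O)c1cc(CC=C(C)C)c(O[Si](C)(C)C(C)(C)C)c(CC=C(C)C)c1O | intermediate
10 | N,N-dimethylformamide dimethyl acetal | COC(OC)N(C)C | starting material
11 | (E)-1-[4-(tert-butyldimethylsilyloxy)-2-hydroxy-3,5-diprenylphenyl]-3-(dimethylamino)prop-2-en-1-one | CN(C)/C=C/C(=O)c1cc(CC=C(C)C)c(O[Si](C)(C)C(C)(C)C)c(CC=C(C)C)c1O | intermediate
12 | 7-(tert-butyldimethylsilyloxy)-6,8-diprenyl-4H-chromen-4-one (fragment 1) | O=c1ccoc2c(CC=C(C)C)c(O[Si](C)(C)C(C)(C)C)c(CC=C(C)C)cc12 | intermediate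
13 | 4-bromophenol | Oc1ccc(Br)cc1 | starting material
14 | 1-bromo-4-(2-methylbut-3-yn-2-yloxy)benzene | CC(C)(C#C)Oc1ccc(Br)cc1 | intermediate
15 | 1-bromo-4-(2-methylbut-3-en-2-yloxy)benzene | CC(C)(C=C)Oc1ccc(Br)cc1 | intermediate
16 | 4-bromo-2-prenylphenol | CC(C)=CCc1cc(Br)ccc1O | intermediate
17 | (4-bromo-2-prenylphenoxy)(tert-butyl)dimethylsilane | CC(C)=CCc1cc(Br)ccc1O[Si](C)(C)C(C)(C)C | intermediate
18 | [4-(tert-butyldimethylsilyloxy)-3-prenylphenyl]lithium | [Li]c1ccc(O[Si](C)(C)C(C)(C)C)c(CC=C(C)C)c1 | intermediate
19 | lithium [4-(tert-butyldimethylsilyloxy)-3-prenylphenyl]triisopropoxyborate | [Li+].CC(C)O[B-](OC(C)C)(OC(C)C)c1ccc(O[Si](C)(C)C(C)(C)C)c(CC=C(C)C)c1 | intermediate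
20 | 4-(tert-butyldimethylsilyloxy)-3-prenylphenylboronic acid (fragment 2) | CC(C)=CCc1cc(B(O)O)ccc1O[Si](C)(C)C(C)(C)C | intermediate
21 | (2S)-7-(tert-butyldimethylsilyloxy)-2-[4-(tert-butyldimethylsilyloxy)-3-prenylphenyl]-6,8-diprenylchroman-4-one | CC(C)=CCc1cc([C@@H]2CC(=O)c3cc(CC=C(C)C)c(O[Si](C)(C)C(C)(C)C)c(CC=C(C)C)c3O2)ccc1O[Si](C)(C)C(C)(C)C | intermediate
22 | (2S)-7-hydroxy-2-(4-hydroxy-3-prenylphenyl)-6,8-diprenylchroman-4-one | CC(C)=CCc1cc([C@@H]2CC(=O)c3cc(CC=C(C)C)c(O)c(CC=C(C)C)c3O2)ccc1O | target

Total step count: 16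
Longest linear sequence: 11 steps (steps 1 to 9, then 15 and 16); fragment 2 takes 5 steps (10 to 14).

**Steps most likely to fail**

Step 15. Insertion into the electron-rich chromone with its crowded ring A may be slow enough that protodeboronation of the electron-rich boronic acid consumes the partner, or the ligand may discriminate the two faces poorly. The fallback builds ring C by intramolecular oxa-Michael addition of a 2'-hydroxychalcone and sets out from 8 and 16.
- Ketone 8 is alkylated at the non-chelated hydroxyl (MOMCl, K2CO3, acetone) to 2-hydroxy-4-(methoxymethoxy)-3,5-diprenylacetophenone F1.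
- Phenol 16 is converted (MOMCl, iPr2NEt, CH2Cl2) into 4-bromo-1-(methoxymethoxy)-2-prenylbenzene F2, and bromine–lithium exchange with n-BuLi followed by DMF should give 4-(methoxymethoxy)-3-prenylbenzaldehyde F3.
- Claisen–Schmidt condensation of F1 with F3 (KOH, EtOH/H2O, rt) should give (E)-2'-hydroxy-4,4'-bis(methoxymethoxy)-3,3',5'-triprenylchalcone F4.
- Acetal cleavage (3 M HCl, MeOH, 40 °C) should free (E)-2',4',4-trihydroxy-3,3',5'-triprenylchalcone F5.
- Cyclisation (NaOAc, EtOH, reflux) should give racemic 7,4'-dihydroxy-6,8,3'-triprenylflavanone F6.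
- Preparative HPLC on a polysaccharide carbamate chiral stationary phase sets aside the (2R)-7,4'-dihydroxy-6,8,3'-triprenylflavanone F7, and the route is rejoined at the target 22.

Step 8. Methanol and dimethylamine released at 90 °C may strip the aryl silyl ether, after which the acetal would methylate the freed 4-oxygen. The fallback closes the pyranone before any silyl group is present and sets out from 8.
- Claisen condensation with ethyl formate (NaH in excess, THF, 0 °C to rt) should give, after acidic work-up, the cyclic hemiacetal 2,7-dihydroxy-6,8-diprenylchroman-4-one F8.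
- Dehydration in AcOH at 80 °C should give 7-hydroxy-6,8-diprenyl-4H-chromen-4-one F9.
- Silylation (TBSCl, imidazole, DMF) rejoins the route at 12.

Step 3. On the acyl-deactivated ring the tertiary allyl aryl ether may fragment (loss of isoprene back to the phenol) faster than it rearranges, and the hot ortho-prenylphenol may cyclise to chromans. The fallback replaces O-alkylation and rearrangement by direct C-alkylation and sets out from 1. Treating 1 with prenyl bromide in aqueous KOH at 0 °C to rt alkylates the ambident phenoxide at C3, the carbon between the two oxygens. Chromatographic removal of O-alkylated and dialkylated material rejoins the route at 5. This replaces steps 1 to 3 in one operation and makes no new compound.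

Further compounds
F1 | step 15 | 2-hydroxy-4-(methoxymethoxy)-3,5-diprenylacetophenone | CC(=O)c1cc(CC=C(C)C)c(OCOC)c(CC=C(C)C)c1O
F2 | step 15 | 4-bromo-1-(methoxymethoxy)-2-prenylbenzene | COCOc1ccc(Br)cc1CC=C(C)C
F3 | step 15 | 4-(methoxymethoxy)-3-prenylbenzaldehyde | COCOc1ccc(C=O)cc1CC=C(C)C
F4 | step 15 | (E)-2'-hydroxy-4,4'-bis(methoxymethoxy)-3,3',5'-triprenylchalcone | COCOc1ccc(/C=C/C(=O)c2cc(CC=C(C)C)c(OCOC)c(CC=C(C)C)c2O)cc1CC=C(C)C
F5 | step 15 | (E)-2',4',4-trihydroxy-3,3',5'-triprenylchalcone | CC(C)=CCc1cc(/C=C/C(=O)c2cc(CC=C(C)C)c(O)c(CC=C(C)C)c2O)ccc1O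
F6 | step 15 | racemic 7,4'-dihydroxy-6,8,3'-triprenylflavanone | CC(C)=CCc1cc(C2CC(=O)c3cc(CC=C(C)C)c(O)c(CC=C(C)C)c3O2)ccc1O
F7 | step 15 | (2R)-7,4'-dihydroxy-6,8,3'-triprenylflavanone | CC(C)=CCc1cc([C@H]2CC(=O)c3cc(CC=C(C)C)c(O)c(CC=C(C)C)c3O2)ccc1O
F8 | step 8 | 2,7-dihydroxy-6,8-diprenylchroman-4-one | O=C1CC(O)Oc2c(CC=C(C)C)c(O)c(CC=C(C)C)cc12
F9 | step 8 | 7-hydroxy-6,8-diprenyl-4H-chromen-4-one | O=c1ccoc2c(CC=C(C)C)c(O)c(CC=C(C)C)cc12
F0 | step 3 | none | none
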